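The target is disconnected at the ring-fusion bond C5–C10 together with C8–C9, which opens both rings into an acyclic E-enone/E,E-diene. One Lewis-acid-promoted intramolecular Diels–Alder reaction then closes ring A (through the C1–C4 tether) and cyclohexene ring B, setting C5, C9 and quaternary C10 relative to the C3 silyloxy stereocentre. The step exploits the cis relationship of the C10 methyl and the C9 side chain, which maps onto an E-trisubstituted enone. Its temporary C11 carbonyl activates the dienophile and is deleted afterwards. The C6=C7 alkene of the adduct is later moved to C7=C8 through the C17 aldehyde.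

Key step: step 6

Remark: labdane numbering is used (ring A = C1–C5 and C10, ring B = C5–C10, C11–C16 = side chain, C17 = hydroxymethyl carbon, C20 = C10 methyl); 1, 2, 6, 10 and (−)-Ipc2BH are assumed to be catalogue chemicals.

Step 1
Reactants: 1 pent-4-ynal; 2 3-methylbuta-1,2-diene
Product: 4 (4R)-3,3-dimethylhept-1-en-6-yn-4-ol, via prenyl-diisopinocampheylborane 3 (not isolated)
Conditions: (−)-Ipc2BH [from (+)-α-pinene], 2, THF, −25 → 0 °C; then 1, Et2O, −78 °C; then NaOH, H2O2
Reagents that add atoms: (−)-diisopinocampheylborane, B([C@@H]1C[C@@H]2C[C@H]([C@H]1C)C2(C)C)[C@@H]1C[C@@H]2C[C@H]([C@H]1C)C2(C)C (its boron and isopinocampheyl groups are carried only in 3)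
Why: Brown-type allylboration, in which hydroboration of the allene gives the γ,γ-dimethylallylborane that adds to the aldehyde through a chair six-membered transition state with allylic transposition, creating quaternary C4 and the C5=C6 vinyl group, while the (+)-α-pinene-derived ligands direct attack to the Si face and should give the (R)-carbinol at C3.

Step 2
Reactants: 4 (4R)-3,3-dimethylhept-1-en-6-yn-4-ol
Product: 5 tert-butyl{[(4R)-3,3-dimethylhept-1-en-6-yn-4-yl]oxy}dimethylsilane
Conditions: TBSOTf, 2,6-lutidine, CH2Cl2, −78 → 0 °C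
Reagents that add atoms: tert-butyldimethylsilyl triflate, CC(C)(C)[Si](C)(C)OS(=O)(=O)C(F)(F)F
Why: Silyl ether formation with the reactive triflate should overcome the neopentyl-type hindrance at C3 and masks the alcohol against the acid chloride and Lewis acids used later.

Step 3
Reactants: 6 (3R)-5-methoxy-3-methyl-5-oxopentanoic acid
Product: 7 methyl (3S)-5-chloro-3-methyl-5-oxopentanoate
Conditions: (COCl)2, DMF (cat.), CH2Cl2, 0 °C → rt; used at once
Reagents that add atoms: oxalyl chloride, ClC(=O)C(=O)Cl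
Why: Acid chloride formation through the chloroiminium (Vilsmeier-type) catalyst leaves the methyl ester and the C13 stereocentre untouched (the descriptor changes only because chlorine raises the priority of that arm).

Step 4
Reactants: 5 tert-butyl{[(4R)-3,3-dimethylhept-1-en-6-yn-4-yl]oxy}dimethylsilane; 7 methyl (3S)-5-chloro-3-methyl-5-oxopentanoate
Product: 9 methyl (3R,6E,10R)-10-[(tert-butyldimethylsilyl)oxy]-3,7,11,11-tetramethyl-5-oxotrideca-6,12-dienoate, via alkenyldimethylalane 8 (not isolated)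
Conditions: Me3Al, Cp2ZrCl2 (cat.), CH2Cl2, 0 °C → rt; volatiles removed; then 7, Pd(PPh3)4 (cat.), THF, 0 °C → rt
Reagents that add atoms: trimethylaluminium, C[Al](C)C
Why: Zirconium-catalysed syn methylalumination of the terminal alkyne (Negishi carboalumination) places the C20 methyl cis to aluminium, and acylation of the alkenylalane by 7 under zerovalent palladium catalysis proceeds with retention, so three components are joined in one operation to the E-enone with acyl cis to methyl.

Step 5
Reactants: 9 methyl (3R,6E,10R)-10-[(tert-butyldimethylsilyl)oxy]-3,7,11,11-tetramethyl-5-oxotrideca-6,12-dienoate; 10 tert-butyl{[(2E)-3-iodoprop-2-en-1-yl]oxy}dimethylsilane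
Product: 11 methyl (3R,6E,10R,12E,14E)-10,16-bis[(tert-butyldimethylsilyl)oxy]-3,7,11,11-tetramethyl-5-oxohexadeca-6,12,14-trienoate
Conditions: Pd(OAc)2 (cat.), Bu4NCl, KOAc, DMF, 40 °C
Reagents that add atoms: none
Why: Heck reaction, in which the alkenylpalladium species from 10 inserts the neopentyl-type vinyl group at its CH2 terminus and β-hydride elimination, possible only towards C6 because C4 is quaternary, should give the E,E-diene while the hindered trisubstituted enone stays inert.

Step 6
Reactants: 11 methyl (3R,6E,10R,12E,14E)-10,16-bis[(tert-butyldimethylsilyl)oxy]-3,7,11,11-tetramethyl-5-oxohexadeca-6,12,14-trienoate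
Product: 12 methyl (3R)-5-[(1R,2R,4aS,6R,8aR)-6-[(tert-butyldimethylsilyl)oxy]-2-{[(tert-butyldimethylsilyl)oxy]methyl}-5,5,8a-trimethyl-1,2,4a,5,6,7,8,8a-octahydronaphthalen-1-yl]-3-methyl-5-oxopentanoate
Conditions: Me2AlCl (2.2 equiv), CH2Cl2, −78 → −20 °C; 1 M HCl quench
Reagents that add atoms: none
Why: Coordination of Me2AlCl to the C11 ketone lowers the enone LUMO and triggers a concerted, asynchronous normal-demand [4+2] cycloaddition in which the enone β-carbon C10 bonds to diene terminus C5 and C9 bonds to C8. The closest known reaction type is the Lewis-acid-promoted type 1 intramolecular Diels–Alder reaction of E-enone-terminated 1,7,9-decatrienes, which gives trans-fused octalins. Ring B (cyclohexene) is closed by the cycloaddition itself, and ring A (six-membered carbocycle) is closed in the fused mode through the four-carbon C1–C4 tether by the C5–C10 bond. The cis relationship of the C9 acyl chain and the C10 methyl follows from the E enone geometry (suprafacial addition), the trans C5-H/C10-methyl fusion from the endo orientation of the complexed ketone with the tether exo, the transient C8 centre from the E,E diene, and the absolute sense from the C3 silyloxy group occupying the pseudo-equatorial site of the chair-like tether. The step needs endo/exo and π-facial selectivity: Lewis acid complexation should accentuate the endo preference, the C3 stereocentre next to the C4 gem-dimethyl group (which also accelerates closure, Thorpe–Ingold effect) should bias the face, and the tether fixes the regiochemistry.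

Step 7
Reactants: 12 methyl (3R)-5-[(1R,2R,4aS,6R,8aR)-6-[(tert-butyldimethylsilyl)oxy]-2-{[(tert-butyldimethylsilyl)oxy]methyl}-5,5,8a-trimethyl-1,2,4a,5,6,7,8,8a-octahydronaphthalen-1-yl]-3-methyl-5-oxopentanoate
Product: 14 methyl (3R)-5-[(1R,2R,4aS,6R,8aS)-6-[(tert-butyldimethylsilyl)oxy]-2-{[(tert-butyldimethylsilyl)oxy]methyl}-5,5,8a-trimethyl-1,2,4a,5,6,7,8,8a-octahydronaphthalen-1-yl]-3-methylpentanoate, via tosylhydrazone 13 (not isolated)
Conditions: TsNHNH2, EtOH, 75 °C; solvent exchange; catecholborane, CHCl3, 0 °C → rt; then NaOAc·3H2O, 60 °C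
Reagents that add atoms: 4-methylbenzenesulfonohydrazide, Cc1ccc(cc1)S(=O)(=O)NN (its atoms are carried only in 13)
Why: Caglioti-type deoxygenation, in which the tosylhydrazone is hydroborated at C=N and acetate-induced loss of sulfinate and dinitrogen delivers the C11 methylene, should leave the ester, the alkene and the silyl ethers intact, and C9 already holds its equatorial configuration.

Step 8
Reactants: 14 methyl (3R)-5-[(1R,2R,4aS,6R,8aS)-6-[(tert-butyldimethylsilyl)oxy]-2-{[(tert-butyldimethylsilyl)oxy]methyl}-5,5,8a-trimethyl-1,2,4a,5,6,7,8,8a-octahydronaphthalen-1-yl]-3-methylpentanoate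
Product: 15 methyl (3R)-5-[(1R,2R,4aS,6R,8aS)-6-hydroxy-2-(hydroxymethyl)-5,5,8a-trimethyl-1,2,4a,5,6,7,8,8a-octahydronaphthalen-1-yl]-3-methylpentanoate
Conditions: HF·pyridine, pyridine, THF, 0 °C → rt
Reagents that add atoms: none
Why: Fluoride-mediated desilylation under non-basic conditions should remove both silyl ethers without touching the methyl ester.

Step 9
Reactants: 15 methyl (3R)-5-[(1R,2R,4aS,6R,8aS)-6-hydroxy-2-(hydroxymethyl)-5,5,8a-trimethyl-1,2,4a,5,6,7,8,8a-octahydronaphthalen-1-yl]-3-methylpentanoate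
Product: 17 methyl (3R)-5-[(1S,4aS,6R,8aR)-2-formyl-6-hydroxy-5,5,8a-trimethyl-1,4,4a,5,6,7,8,8a-octahydronaphthalen-1-yl]-3-methylpentanoate, via β,γ-unsaturated aldehyde 16 (not isolated)
Conditions: TEMPO (cat.), PhI(OAc)2, CH2Cl2, rt; then DBU (excess), rt
Reagents that add atoms: none
Why: Oxoammonium (TEMPO) oxidation is selective for the primary C17 alcohol over the hindered secondary C3 alcohol, and base-mediated isomerisation of the β,γ-unsaturated aldehyde through its dienolate should move the alkene into conjugation at C7=C8, erasing the C8 centre and leaving C9 untouched.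

Step 10
Reactants: 17 methyl (3R)-5-[(1S,4aS,6R,8aR)-2-formyl-6-hydroxy-5,5,8a-trimethyl-1,4,4a,5,6,7,8,8a-octahydronaphthalen-1-yl]-3-methylpentanoate
Product: 18 methyl (3R)-5-[(1S,4aS,6R,8aS)-6-hydroxy-2-(hydroxymethyl)-5,5,8a-trimethyl-1,4,4a,5,6,7,8,8a-octahydronaphthalen-1-yl]-3-methylpentanoate
Conditions: NaBH4, CeCl3·7H2O, MeOH, −20 °C
Reagents that add atoms: none
Why: Luche reduction should reduce the enal 1,2-selectively to the allylic alcohol without affecting the methyl ester or the trisubstituted alkene.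

Compound list
1 | pent-4-ynal | C#CCCC=O | starting material
2 | 3-methylbuta-1,2-diene | CC(C)=C=C | starting material
3 | (3-methylbut-2-en-1-yl)bis(isopinocampheyl)borane, isopinocampheyl groups from (+)-α-pinene | CC(C)=CCB([C@@H]1C[C@@H]2C[C@H]([C@H]1C)C2(C)C)[C@@H]1C[C@@H]2C[C@H]([C@H]1C)C2(C)C | intermediate
4 | (4R)-3,3-dimethylhept-1-en-6-yn-4-ol | C#CCC[C@@H](O)C(C)(C)C=C | intermediate
5 | tert-butyl{[(4R)-3,3-dimethylhept-1-en-6-yn-4-yl]oxy}dimethylsilane | C#CCC[C@@H](O[Si](C)(C)C(C)(C)C)C(C)(C)C=C | intermediate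
6 | (3R)-5-methoxy-3-methyl-5-oxopentanoic acid | COC(=O)C[C@H](C)CC(=O)O | starting material
7 | methyl (3S)-5-chloro-3-methyl-5-oxopentanoate | COC(=O)C[C@H](C)CC(=O)Cl | intermediate
8 | {(1E,5R)-5-[(tert-butyldimethylsilyl)oxy]-2,6,6-trimethylocta-1,7-dien-1-yl}dimethylalumane | C[Al](C)/C=C(\C)CC[C@@H](O[Si](C)(C)C(C)(C)C)C(C)(C)C=C | intermediate
9 | methyl (3R,6E,10R)-10-[(tert-butyldimethylsilyl)oxy]-3,7,11,11-tetramethyl-5-oxotrideca-6,12-dienoate | COC(=O)C[C@H](C)CC(=O)/C=C(\C)CC[C@@H](O[Si](C)(C)C(C)(C)C)C(C)(C)C=C | intermediate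
10 | tert-butyl{[(2E)-3-iodoprop-2-en-1-yl]oxy}dimethylsilane | I/C=C/CO[Si](C)(C)C(C)(C)C | starting material
11 | methyl (3R,6E,10R,12E,14E)-10,16-bis[(tert-butyldimethylsilyl)oxy]-3,7,11,11-tetramethyl-5-oxohexadeca-6,12,14-trienoate | COC(=O)C[C@H](C)CC(=O)/C=C(\C)CC[C@@H](O[Si](C)(C)C(C)(C)C)C(C)(C)/C=C/C=C/CO[Si](C)(C)C(C)(C)C | intermediate
12 | methyl (3R)-5-[(1R,2R,4aS,6R,8aR)-6-[(tert-butyldimethylsilyl)oxy]-2-{[(tert-butyldimethylsilyl)oxy]methyl}-5,5,8a-trimethyl-1,2,4a,5,6,7,8,8a-octahydronaphthalen-1-yl]-3-methyl-5-oxopentanoate (trans-fused; C9 acyl, C10 methyl and C8 silyloxymethyl cis; C3 silyloxy equatorial) | COC(=O)C[C@H](C)CC(=O)[C@@H]1[C@H](CO[Si](C)(C)C(C)(C)C)C=C[C@@H]2C(C)(C)[C@H](O[Si](C)(C)C(C)(C)C)CC[C@@]12C | intermediate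
13 | N-tosylhydrazone of 12 at C11 (C=N geometry not defined) | COC(=O)C[C@H](C)CC(=NNS(=O)(=O)c1ccc(C)cc1)[C@@H]1[C@H](CO[Si](C)(C)C(C)(C)C)C=C[C@@H]2C(C)(C)[C@H](O[Si](C)(C)C(C)(C)C)CC[C@@]12C | intermediate
14 | methyl (3R)-5-[(1R,2R,4aS,6R,8aS)-6-[(tert-butyldimethylsilyl)oxy]-2-{[(tert-butyldimethylsilyl)oxy]methyl}-5,5,8a-trimethyl-1,2,4a,5,6,7,8,8a-octahydronaphthalen-1-yl]-3-methylpentanoate | COC(=O)C[C@H](C)CC[C@@H]1[C@H](CO[Si](C)(C)C(C)(C)C)C=C[C@@H]2C(C)(C)[C@H](O[Si](C)(C)C(C)(C)C)CC[C@@]12C | intermediate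
15 | methyl (3R)-5-[(1R,2R,4aS,6R,8aS)-6-hydroxy-2-(hydroxymethyl)-5,5,8a-trimethyl-1,2,4a,5,6,7,8,8a-octahydronaphthalen-1-yl]-3-methylpentanoate | COC(=O)C[C@H](C)CC[C@@H]1[C@H](CO)C=C[C@@H]2C(C)(C)[C@H](O)CC[C@@]12C | intermediate
16 | methyl (3R)-5-[(1R,2R,4aS,6R,8aS)-2-formyl-6-hydroxy-5,5,8a-trimethyl-1,2,4a,5,6,7,8,8a-octahydronaphthalen-1-yl]-3-methylpentanoate | COC(=O)C[C@H](C)CC[C@@H]1[C@H](C=O)C=C[C@@H]2C(C)(C)[C@H](O)CC[C@@]12C | intermediate
17 | methyl (3R)-5-[(1S,4aS,6R,8aR)-2-formyl-6-hydroxy-5,5,8a-trimethyl-1,4,4a,5,6,7,8,8a-octahydronaphthalen-1-yl]-3-methylpentanoate | COC(=O)C[C@H](C)CC[C@@H]1C(C=O)=CC[C@@H]2C(C)(C)[C@H](O)CC[C@@]12C | intermediate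
18 | methyl (3R)-5-[(1S,4aS,6R,8aS)-6-hydroxy-2-(hydroxymethyl)-5,5,8a-trimethyl-1,4,4a,5,6,7,8,8a-octahydronaphthalen-1-yl]-3-methylpentanoate (CNP0313905.1) | COC(=O)C[C@H](C)CC[C@@H]1C(CO)=CC[C@@H]2C(C)(C)[C@H](O)CC[C@@]12C | target

Total step count: 10. Longest linear sequence: 9 (steps 1, 2 and 4–10, from pent-4-ynal).

Steps most likely to fail

Step 6 (key cycloaddition). The exo pathway leading to cis ring fusion may compete, because the trans-fused transition state carries the 1,3-relationship between the axial C4 methyl and the C10 methyl. The π-facial bias may also be eroded, since a silyloxy group next to a gem-dimethyl carbon has only a modest equatorial preference, and the Lewis-acid-complexed β,β-disubstituted enone may react slowly or lose its E geometry. The fallback changes the dienophile from a complexed ketone to a cationic one and sets out from 11. The ketone is converted with 1,2-bis(trimethylsilyloxy)ethane and catalytic TMSOTf in CH2Cl2 at −78 °C into the 1,3-dioxolane ketal of 11 F1. Catalytic TfOH at −78 °C should then open the dioxolane to an alkoxyallyl (dioxolanylium-type) cation, a much stronger dienophile, which should undergo the ionic Diels–Alder cyclisation with endo preference and reclose to the 1,3-dioxolane ketal of 12 F2. Mild hydrolysis (PPTS, wet acetone) returns ketone 12, where the route is rejoined.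

Step 5 (Heck coupling). Insertion into the vinyl group next to quaternary C4 may be slow, so that decomposition of the alkenyl iodide, palladium hydride isomerisation of the diene or premature uncatalysed cycloaddition can take over. The fallback builds the diene by olefination before the enone is made and sets out from 5. Selective ozonolysis of the vinyl group (O3, CH2Cl2, −78 °C, indicator-controlled; PPh3) gives (3R)-3-[(tert-butyldimethylsilyl)oxy]-2,2-dimethylhept-6-ynal F3. A vinylogous Horner–Wadsworth–Emmons reaction with triethyl 4-phosphonocrotonate (LiHMDS, THF, −78 → 0 °C) gives ethyl (2E,4E,7R)-7-[(tert-butyldimethylsilyl)oxy]-6,6-dimethylundeca-2,4-dien-10-ynoate F4. Reduction with i-Bu2AlH (CH2Cl2, −78 °C) gives (2E,4E,7R)-7-[(tert-butyldimethylsilyl)oxy]-6,6-dimethylundeca-2,4-dien-10-yn-1-ol F5, and silylation (TBSCl, imidazole, DMF) gives its bis-silyl ether, (2E,4E,7R)-1,7-bis[(tert-butyldimethylsilyl)oxy]-6,6-dimethylundeca-2,4-dien-10-yne F6. Methylalumination as in step 4 (Me3Al, Cp2ZrCl2 cat.) gives the alkenyldimethylalane of F6 F7, which is acylated with 7 under Pd(PPh3)4 catalysis to give 11, where the route is rejoined.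

Step 7 (deoxygenation at C11). Hydrazone formation at the ketone, which is flanked by the tertiary C9 next to quaternary C10, may stall, and the hydrazone may eliminate to an alkene instead of being reduced. The fallback replaces the hydrazone by a thioketal and sets out from 12. Reaction with ethane-1,2-dithiol and BF3·OEt2 (CH2Cl2, 0 °C) gives the 1,3-dithiolane of 12 F8, and radical desulfurisation (Bu3SnH, AIBN, toluene, 110 °C), which spares the ring alkene and the ester, gives 14, where the route is rejoined.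

Further compounds
F1 | step 6 | 1,3-dioxolane ketal of 11 | COC(=O)C[C@H](C)CC1(OCCO1)/C=C(\C)CC[C@@H](O[Si](C)(C)C(C)(C)C)C(C)(C)/C=C/C=C/CO[Si](C)(C)C(C)(C)C
F2 | step 6 | 1,3-dioxolane ketal of 12 | COC(=O)C[C@H](C)CC3(OCCO3)[C@@H]1[C@H](CO[Si](C)(C)C(C)(C)C)C=C[C@@H]2C(C)(C)[C@H](O[Si](C)(C)C(C)(C)C)CC[C@@]12C
F3 | step 5 | (3R)-3-[(tert-butyldimethylsilyl)oxy]-2,2-dimethylhept-6-ynal | C#CCC[C@@H](O[Si](C)(C)C(C)(C)C)C(C)(C)C=O
F4 | step 5 | ethyl (2E,4E,7R)-7-[(tert-butyldimethylsilyl)oxy]-6,6-dimethylundeca-2,4-dien-10-ynoate | C#CCC[C@@H](O[Si](C)(C)C(C)(C)C)C(C)(C)/C=C/C=C/C(=O)OCC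
F5 | step 5 | (2E,4E,7R)-7-[(tert-butyldimethylsilyl)oxy]-6,6-dimethylundeca-2,4-dien-10-yn-1-ol | C#CCC[C@@H](O[Si](C)(C)C(C)(C)C)C(C)(C)/C=C/C=C/CO
F6 | step 5 | (2E,4E,7R)-1,7-bis[(tert-butyldimethylsilyl)oxy]-6,6-dimethylundeca-2,4-dien-10-yne | C#CCC[C@@H](O[Si](C)(C)C(C)(C)C)C(C)(C)/C=C/C=C/CO[Si](C)(C)C(C)(C)C
F7 | step 5 | alkenyldimethylalane of F6 | C[Al](C)/C=C(\C)CC[C@@H](O[Si](C)(C)C(C)(C)C)C(C)(C)/C=C/C=C/CO[Si](C)(C)C(C)(C)C
F8 | step 7 | 1,3-dithiolane of 12 | COC(=O)C[C@H](C)CC3(SCCS3)[C@@H]1[C@H](CO[Si](C)(C)C(C)(C)C)C=C[C@@H]2C(C)(C)[C@H](O[Si](C)(C)C(C)(C)C)CC[C@@]12C
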